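I had no constants for the solid electrophile going into solution, but I had two runs, and I had to decide whether the next flask should be charged as planned and stopped at 3.0 h.

| setting | Tuesday's | Wednesday's | flask |
|---|---|---|---|
| solid electrophile | 28 mM | 44 mM | 20 mM |
| nucleophile | 40 mM | 40 mM | 40.0 mM |
| free base | 40 mM | 40 mM | 40.0 mM |
| remark | run made earlier | run made earlier |  |
| time |  |  | 3.0 h |

| run | time / h | product / % | solid electrophile / % |
|---|---|---|---|
| Tuesday's | 0.417 | 1.0 | 93.7 |
| Tuesday's | 1.33 | 5.2 | 79.4 |
| Tuesday's | 2.50 | 14.3 | 65.2 |
| Tuesday's | 4.00 | 28.0 | 48.6 |
| Wednesday's | 0.417 | 0.5 | 95.7 |
| Wednesday's | 1.33 | 3.7 | 86.9 |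
| Wednesday's | 2.50 | 9.4 | 77.9 |
| Wednesday's | 4.00 | 17.6 | 67.3 |

(scatter of a reading: 0.3 percentage points)

- at the start none of the solid electrophile is in solution

* amount of product at 3.0 h, in percent of the solid electrophile charged
* the change that raises the amount of product at 3.0 h, in percent of the solid electrophile charged most ("none" if none brings more than 2 percentage points) (zeta / alpha / gamma / theta / none)
* amount of product at 3.0 h, in percent of the solid electrophile charged, after gamma

- zeta: doubling the dissolution coefficient of the solid electrophile, all else as stated
- alpha: doubling the solubility of the solid electrophile, all else as stated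
- gamma: doubling the amount of nucleophile, all else as stated
- theta: doubling the amount of free base, all else as stated

The solid electrophile is the limiting reagent in this flask, charged in a smaller amount than the nucleophile, and its balance splits the charge into solid, dissolved electrophile and product. I multiplied the fraction gone from the solid by the charge and got 9.74 mM on Tuesday and 9.72 mM on Wednesday at 2.50 h, although Wednesday's charge was larger. So, with nucleophile and free base as charged in both runs, I took the amount gone from the solid by a given time as independent of the charge while solid remained. A straight line through Tuesday's readings at 2.50 h and 4.00 h gave 11.3 mM at 3.0 h. For this flask that makes 56.5%, the cleared fraction, meaning the part of a charge gone from the solid by a given time. It stayed below the whole charge, so I expected solid to remain in the flask.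

Product amounts also coincided, at 7.84 mM on Tuesday and 7.74 mM on Wednesday at 4.00 h. A straight line through Tuesday's product readings at 2.50 h and 4.00 h gave 5.28 mM at 3.0 h, or 26.4% of this flask's charge, and I decided to charge it as planned.

The forecast gave 26%, chose alpha, and gave 40% after gamma, reasoning that “dissolution doesn't depend on solid load”.

The flask gave 26.9%, alpha was the best change, raising the product by 22 percentage points, and gamma gave 40.6%.

    electrophile + nucleophile → acid set free + product (k = 13.0 M⁻¹ h⁻¹)
    nucleophile + acid set free ⇌ protonated nucleophile, settled at all times (K = 14000 M⁻¹)
    acid set free + free base ⇌ salt of the base, settled at all times (K = 9200 M⁻¹)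
    solid electrophile ⇌ electrophile, rate k4*(cs4 - [electrophile]) while solid is left; crystals form when [electrophile] > cs4 (solubility = 19.0 mM, k = 0.250 h⁻¹)

At 3.00 h this flask held 43.3% as solid, so 56.7% had cleared against my 56.5%. In a neighbouring flask with 8.0 mM charged, the amount I had reckoned comes to 141% of the charge, more than the whole charge, and that neighbouring flask held 0% of solid electrophile and 59.6% of product at 3.00 h.

All runs stem from a simulated flask for substances that don't exist, noise included.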